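If a catalyst is lost at a fixed chance per round, the clock of a flask is not conversion but the rounds each catalyst has made.

common to all: starting material 0.050 M
- Sunday's: second substrate 2 equiv; capture agent 5 mM; free catalyst 1.4 mol%; run made earlier
- Thursday's: second substrate 2 equiv; capture agent 5 mM; free catalyst 2.2 mol%; run made earlier
- Saturday's: second substrate 2 equiv; capture agent 10 mM; free catalyst 1 mol%; run made earlier
- flask: second substrate 2.00 equiv; capture agent 5.00 mM; free catalyst 1 mol%

- Sunday's (time / h: target / %): 0.417: 1.5; 1.33: 5.1; 2.00: 6.8; 3.00: 9.2; 5.00: 14.6
- Thursday's (time / h: target / %): 1.00: 7.3; 2.00: 11.5; 3.00: 15.5; 4.00: 21.0; 5.00: 25.7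
- Saturday's (time / h: target / %): 1.00: 0.8; 2.00: 3.7; 3.00: 6.0; 4.00: 8.4; 5.00: 10.1

(readings scatter by 1 percentage point)

- the analysis behind the earlier runs scatters by 1 percentage point, standard deviation
- no earlier run changes the charge of second substrate; that part of a forecast is a guess

* apparent order in second substrate when 20% of the starting material are converted (percent change of the rate of making target for one percent more second substrate charged)
* apparent order in free catalyst when 20% of the starting material are converted (percent change of the rate of making target for one percent more free catalyst charged)

For the flask, 20.0 is the number of rounds demanded, the target made per catalyst charged at the level looked at, which is the turnover number. Thursday's last reading shows the furthest turnover of the runs, about 11.7 rounds, although its 25.7% of target lies past the level in conversion. So these two amounts are compared: rounds demanded and rounds shown, and the first is 1.71 times the second. Counted in rounds, the flask's level therefore lies beyond the readings. In the flask, capture agent stands at ten times the catalyst charged, so its charge could take up the catalyst one for one.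

The logarithms of the last readings of Sunday's and Thursday's runs, against those of their loadings, give a read order in catalyst of 1.25. The reckoning here puts the order at the level above that reading, since the same conversion asks 20.0 rounds at the flask's loading and 9.09 at Thursday's. The order in second substrate stays a guess. The forecast says 1.1 in catalyst, lower than that reading, and 0.5 in second substrate, seeing “no sign of a strong change by 20%”.

The simulation gives 2.9 in catalyst and −0.29 in second substrate.

    second substrate + free catalyst ⇌ catalyst intermediate B (K = 6.70 M⁻¹, k = 1.20 M⁻¹ s⁻¹)
    catalyst intermediate A + capture agent → trapped intermediate (k = 0.0330 M⁻¹ s⁻¹)
    catalyst intermediate A → free catalyst + target (k = 0.00470 s⁻¹)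
    catalyst intermediate B → free catalyst + second product (k = 0.00550 s⁻¹)
    starting material + free catalyst ⇌ catalyst intermediate A (K = 9.90 M⁻¹, k = 0.120 M⁻¹ s⁻¹)

In the flask at 8.00 h, catalyst intermediate A goes to free catalyst and target 30 times as fast as it goes with capture agent to trapped intermediate, and the 20.0 rounds demanded stand below that ratio; when 20% of the starting material is converted, at 11.3 h, 65.5% of the catalyst is trapped intermediate. After 80.0 h the flask holds 30.0% of target with 99.9% of its catalyst trapped. A flask with twice the free catalyst is asked 10.0 rounds for the same level, and its rate comes out 3.91 times as large.

The readings are calculated from invented constants.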